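The ratio to read first for beta and gamma is the one between what stands unfinished early and late in a run at 40 °C.

| flask | substrate | reagent | temperature | remark | time |
|---|---|---|---|---|---|
| summer | 0.40 M (in portions, 3) | 0.32 M | 25 °C | run made earlier; portions every 15 min |  |
| noon | 0.40 M (in portions, 3) | 0.72 M | 40 °C | run made earlier; portions every 15 min |  |
| beta | 0.40 M | 1.00 M | 40 °C | everything together at the start | 30 h |
| gamma | 0.40 M (in portions, 3) | 0.600 M | 40 °C | the portions of substrate follow each other after 15 min, the first at the start | 30 h |

| run | time / h | target / % | substrate / % |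
|---|---|---|---|
| summer | 8.00 | 12 | 57 |
| summer | 15.0 | 27 | 36 |
| summer | 20.0 | 36 | 32 |
| summer | 30.0 | 50 | 23 |
| summer | 40.0 | 60 | 18 |
| noon | 4.00 | 32 | 40 |
| noon | 8.00 | 56 | 23 |
| noon | 10.0 | 67 | 21 |
| noon | 15.0 | 86 | 11 |
| noon | 20.0 | 88 | 8 |

(each reading ± 2 percentage points)

- a reading or a percentage of target counts all its forms, free or not

- the winner by amount of target, in percent of the substrate charged; "neither" if no more than 2 percentage points parts them (beta / gamma / neither)
- how much target is there at the end, in percent of the substrate charged: beta
- how much target is there at the end, in percent of the substrate charged: gamma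

Call the unfinished fraction the part of the charge not yet target. In the noon run it falls by a ratio of 5.67 from 4.00 h to 20.0 h. The logarithm of that ratio over the 16.0 h between gives 0.0471 h⁻¹, the tail rate in decades of unfinished fraction per hour: a pseudo-first-order tail, one decade per 21.2 h. The opening 4.00 h read 0.0419 h⁻¹, so as a reading the pace in decades holds from the start, while the pace in points of target shrinks with the unfinished fraction itself.

My reckoning then takes factors. At the tail rate, the 10.0 h beyond the last reading divide the unfinished fraction by 2.96. Gamma's last portion enters 30.0 min after beta's whole charge, and counting the whole charge that late gives a factor of 1.06. The reagent factor cannot be read, since summer and noon differ in temperature too, so I set it to one. That leaves an estimated 4.06% unfinished, about 95.9% target in each flask, resting on noon readings with a scatter of 2 percentage points. With the reagent factor at one, dosing parts them by an estimated 0.23 points, less than 2 points, so I say neither.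

The forecast differs: 93% for beta, 90% for gamma, winner beta, since “Beta has more reagent and leaves less substrate”.

The flask gives 96.7% for beta and 97.4% for gamma, so the answer is neither.

    crystals ⇌ target, rate k1*(cs1 - [target]) while solid is left; crystals form when [target] > cs1 (solubility = 0.180 M, k = 0.393 min⁻¹)
    reagent + intermediate A ⇌ intermediate B (K = 0.760 M⁻¹, k = 0.0116 M⁻¹ min⁻¹, Ea = 58.0 kJ mol⁻¹, ΔH = −23.0 kJ mol⁻¹)
    substrate ⇌ intermediate A (K = 0.630, k = 0.0118 min⁻¹, Ea = 102 kJ mol⁻¹, ΔH = −27.0 kJ mol⁻¹)
    intermediate A → target (k = 0.00719 min⁻¹, Ea = 89.0 kJ mol⁻¹)
    (constants at 40 °C)

Over the whole 30 h, gamma's tail rate comes to 0.0531 h⁻¹, where the noon run read 0.0471 h⁻¹. The neighbouring flask is gamma with 2.4 M of reagent, 6.00 equiv. It ends at 92.8% target, which is a tail rate of 0.0381 h⁻¹, slower than gamma's. The reagent factor that could not be read before is therefore 0.718 on the rate for this step up. At the end of that flask intermediate B holds 2.99% of the charge, against 0.390% in gamma.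

The runs come from a simulation with made-up constants, and the scatter is random.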